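**Plan**

- Retrosynthesis: cut the enone Cα=Cβ bond (4-methoxybenzaldehyde), then the C7 O–CH3 bond, then the C5–C6 bond of ring A, then the CH2–C(=O) bond of the acetonyl arm, and last the C4–C4a and O1–C2 bonds of the 2H-pyran ring.
- Forward: the 2H-pyran ring is annulated onto 4-hydroxy-6-methyl-2-pyranone, the methyl group is acetylated, and ring A is then built around the finished pyran ring while the pyranone ring is consumed; O-methylation and chalcone formation follow.
- Enabling feature: ring A is an acylphloroglucinol whose C8a–O1 bond and C4a carbon already sit in a 2H,5H-pyrano[4,3-b]pyran-5-one. The lactone carbon becomes C5, the lactone ring oxygen becomes the C7 hydroxyl and the side-chain methylene becomes C6, so the acyl group can only end up at C6.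
- The acyl arm is carried as acetyl through ring formation and extended to the cinnamoyl unit at the end: an enone in the arm would invite conjugate addition, and a 2',6'-dihydroxychalcone would drift towards flavanones.
- Stereochemistry: the target has no stereocenter; its only stereo-element, the E enone, comes from the E1cB dehydration of the last step.

Key step: step 3

**Step 1**
Reactants: 1 4-hydroxy-6-methyl-2H-pyran-2-one; 2 3-methylbut-2-enal
Product: 4 2,2,7-trimethyl-2H,5H-pyrano[4,3-b]pyran-5-one, via 1-oxatriene 3 (not isolated)
Conditions: ethylenediammonium diacetate (10 mol %), CH2Cl2, rt to 40 °C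
Reagents that add atoms: none
Why: Amine-catalysed Knoevenagel condensation at C3 of the hydroxypyranone gives 1-oxatriene 3, which closes by oxa-6π electrocyclization onto the C4 ketone oxygen (formal [3+3] annulation), an established entry to 2H,5H-pyrano[4,3-b]pyran-5-ones; no stereocenter arises because C2 carries two methyl groups.

**Step 2**
Reactants: 4 2,2,7-trimethyl-2H,5H-pyrano[4,3-b]pyran-5-one; 5 N-methoxy-N-methylacetamide
Product: 8 2,2-dimethyl-7-(2-oxopropyl)-2H,5H-pyrano[4,3-b]pyran-5-one, via lithium dienolate 6 (not isolated), via lithium hemiaminal adduct 7 (not isolated)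
Conditions: LiN(iPr)2 (1.1 equiv), THF, −78 °C; then 5 (1.3 equiv), −78 to −20 °C; then cold 1 M HCl
Reagents that add atoms: none
Why: The 7-methyl group is the vinylogous α-position of the lactone (C4a is fully substituted), so LiN(iPr)2 should give the extended enolate 6, and its acylation by the Weinreb amide stops at chelated adduct 7 until acid work-up (Weinreb ketone synthesis), which keeps the more acidic product from quenching unreacted 6.

**Step 3**
Reactants: 8 2,2-dimethyl-7-(2-oxopropyl)-2H,5H-pyrano[4,3-b]pyran-5-one
Product: 10 1-(5,7-dihydroxy-2,2-dimethyl-2H-chromen-6-yl)ethanone, via ring-opened methyl ester 9 (not isolated)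
Conditions: Mg(OMe)2 (4 equiv), MeOH, reflux; then 1 M HCl, 0 °C
Reagents that add atoms: none
Why: Proposed new method: methoxide from Mg(OMe)2 adds to the lactone carbonyl (C5) of 8 and the C5–O6 bond breaks, giving methyl ester 9 as a magnesium chelate whose side chain is a 1,3-diketonate; the closest known reaction type is the Mg(OMe)2-mediated Claisen cyclization of 3,5,7-triketo esters and of 6-(2-oxoalkyl)-4-hydroxy-2-pyranones to acylphloroglucinols, which has not been shown on a pyranone whose C4 oxygen is an ether held in a fused 2H-pyran. The central diketonate carbon then attacks the ester carbon in a 6-exo-trig closure that forms the C5–C6 bond of the chromene, methoxide is expelled, and tautomerization to the phenol form makes ring A aromatic, an irreversible exit. The endocyclic C5=C6 double bond of the 2H-pyran in 9 holds the ester and the diketone arm cis, so the reacting carbons are preorganized, and the ester is a β-alkoxyacrylate, at least as electrophilic as the enolized β-keto ester that cyclizes in the known cases. The step needs C-acylation to win over O-acylation back to the pyranone and over aldol closure: re-lactonization is reversible, the aldol mode is closed because the carbon that becomes C4a bears no hydrogen and could not aromatize, and magnesium chelation of the diketonate directs bond formation to carbon. No stereocenter is formed, and because the pyran ring passes through untouched its oxygen ends at C8a, the lactone carbonyl oxygen at C5, the former ring oxygen O6 at C7 and the acetyl group at C6.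

**Step 4**
Reactants: 10 1-(5,7-dihydroxy-2,2-dimethyl-2H-chromen-6-yl)ethanone
Product: 11 1-(5-hydroxy-7-methoxy-2,2-dimethyl-2H-chromen-6-yl)ethanone
Conditions: MeI (1.05 equiv), K2CO3 (1.1 equiv), acetone, rt
Reagents that add atoms: iodomethane, CI
Why: Williamson-type mono-O-methylation with one equivalent of MeI is expected at the C7 hydroxyl, which is flanked only by H-8, while the C5 hydroxyl is shielded by the peri C4–H and held in the hydrogen bond to the acetyl group, by analogy with partial methylation of C-alkylated phloroacetophenones, where the chelated hydroxyl beside the alkyl group is the one left unalkylated.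

**Step 5**
Reactants: 11 1-(5-hydroxy-7-methoxy-2,2-dimethyl-2H-chromen-6-yl)ethanone; 12 4-methoxybenzaldehyde
Product: 14 (E)-1-(5-hydroxy-7-methoxy-2,2-dimethyl-2H-chromen-6-yl)-3-(4-methoxyphenyl)prop-2-en-1-one, via aldol adduct 13 (not isolated)
Conditions: KOH (excess), EtOH/H2O, rt; then 1 M HCl to pH 5, 0 °C
Reagents that add atoms: none
Why: Claisen–Schmidt condensation: base-mediated aldol addition of methyl ketone 11 to the non-enolizable aldehyde gives aldol 13, whose E1cB dehydration should give the conjugated enone as the thermodynamically favoured E isomer, and the 7-methoxy group leaves only the chelated 5-hydroxyl, so the open chalcone should be kept as with other 2'-hydroxy-6'-methoxychalcones.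

**Compound list**

1 | 4-hydroxy-6-methyl-2H-pyran-2-one | Cc1cc(O)cc(=O)o1 | starting material
2 | 3-methylbut-2-enal | CC(C)=CC=O | starting material
3 | 6-methyl-3-(3-methylbut-2-en-1-ylidene)-2H-pyran-2,4(3H)-dione (1-oxatriene, not isolated) | CC1=CC(=O)C(=CC=C(C)C)C(=O)O1 | intermediate
4 | 2,2,7-trimethyl-2H,5H-pyrano[4,3-b]pyran-5-one | CC1=CC2=C(C=CC(C)(C)O2)C(=O)O1 | intermediate
5 | N-methoxy-N-methylacetamide | CON(C)C(C)=O | starting material
6 | lithium dienolate of 4 (7-methylene form, not isolated) | C=C1C=C2OC(C)(C)C=CC2=C(O[Li])O1 | intermediate
7 | lithium hemiaminal adduct of 6 and 5 (racemic, not isolated) | CC(O[Li])(CC1=CC2=C(C=CC(C)(C)O2)C(=O)O1)N(C)OC | intermediate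
8 | 2,2-dimethyl-7-(2-oxopropyl)-2H,5H-pyrano[4,3-b]pyran-5-one | CC(=O)CC1=CC2=C(C=CC(C)(C)O2)C(=O)O1 | intermediate
9 | methyl 6-(2,4-dioxopentyl)-2,2-dimethyl-2H-pyran-5-carboxylate (present as its magnesium chelate, not isolated) | COC(=O)C1=C(CC(=O)CC(C)=O)OC(C)(C)C=C1 | intermediate
10 | 1-(5,7-dihydroxy-2,2-dimethyl-2H-chromen-6-yl)ethanone | CC(=O)c1c(O)cc2c(c1O)C=CC(C)(C)O2 | intermediate
11 | 1-(5-hydroxy-7-methoxy-2,2-dimethyl-2H-chromen-6-yl)ethanone | CC(=O)c1c(OC)cc2c(c1O)C=CC(C)(C)O2 | intermediate
12 | 4-methoxybenzaldehyde | COc1ccc(C=O)cc1 | starting material
13 | 3-hydroxy-1-(5-hydroxy-7-methoxy-2,2-dimethyl-2H-chromen-6-yl)-3-(4-methoxyphenyl)propan-1-one (racemic aldol adduct, not isolated) | COc1ccc(C(O)CC(=O)c2c(OC)cc3c(c2O)C=CC(C)(C)O3)cc1 | intermediate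
14 | (E)-1-(5-hydroxy-7-methoxy-2,2-dimethyl-2H-chromen-6-yl)-3-(4-methoxyphenyl)prop-2-en-1-one | COc1ccc(/C=C/C(=O)c2c(OC)cc3c(c2O)C=CC(C)(C)O3)cc1 | target

**Step count**

Total steps: 5. Longest linear sequence: 5 steps (1 → 4 → 8 → 10 → 11 → 14).

**Steps most likely to fail**

Step 3 (proposed new method). The side-chain methylene of 8 may be deprotonated first, and the resulting extended enolate may then resist addition of methoxide to the lactone. Methoxide may also add at the vinylogous enol-ether positions C7 and C8a, so that the bicycle degrades before the Claisen closure can occur. The fallback uses known chemistry and sets out from 2. Compound 2 is condensed with commercial 1-(2,4-dihydroxy-6-methoxyphenyl)ethanone F1 under ethylenediammonium diacetate in refluxing xylene (or in pyridine at 140 °C). This amine-mediated chromenylation forms the C–C bond at the carbon between the two hydroxyls, dehydrates, and closes the ring by oxa-6π cyclization through the non-chelated hydroxyl para to the acetyl group. It should give 11 directly, where the route is rejoined before step 5. Here the position of the acetyl group rests on the higher nucleophilicity of the doubly activated ring carbon, not on the ring-exchange logic.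

Step 4. Alkylation may occur at the C5 oxygen or at both oxygens, since both hydroxyls can chelate the acetyl group. The fallback sets out from 10. Exhaustive methylation (Me2SO4 in excess, K2CO3, acetone, reflux) should give 1-(5,7-dimethoxy-2,2-dimethyl-2H-chromen-6-yl)ethanone F2. Treatment with BCl3 (1 equiv, CH2Cl2, −78 to 0 °C) then performs the chelation-directed cleavage of an ortho methyl ether of an aryl ketone. Of the two candidates, the C5 ether is flanked on both sides and twisted out of the ring plane, hence the more basic and more labile, so the demethylation should return 11.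

Step 2. Metalation of 4 may be misdirected (attack of the amide base on the lactone, deprotonation at C8), or adduct 7 may collapse early and the liberated ketone then protonate unreacted 6. The fallback sets out from 1. Double deprotonation with LiN(iPr)2 (2.2 equiv, THF, −78 to 0 °C) and acylation at the methyl terminus with 5 should give 4-hydroxy-6-(2-oxopropyl)-2H-pyran-2-one F3. Annulation of this compound with 2 under the conditions of step 1 then closes the 2H-pyran ring last and rejoins the route at 8.

**Further compounds**

F1 | step 3 | 1-(2,4-dihydroxy-6-methoxyphenyl)ethanone | CC(=O)c1c(O)cc(O)cc1OC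
F2 | step 4 | 1-(5,7-dimethoxy-2,2-dimethyl-2H-chromen-6-yl)ethanone | CC(=O)c1c(OC)cc2c(c1OC)C=CC(C)(C)O2
F3 | step 2 | 4-hydroxy-6-(2-oxopropyl)-2H-pyran-2-one | CC(=O)CC1=CC(O)=CC(=O)O1
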